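**Plan**

- Locants are eudesmane: ring A = C1–C5 and C10; ring B = C5–C10; C10 bears CH3, C4 bears CH3 and OH, C7 bears C11(CH3)2OH. The enabling feature is in ring B: the C8 ketone and the C11 carbinol sit 1,3 across C7 (O=C8–C7–C11–OH), and C7–C8 is a ring B bond. That array is the retron of an intramolecular nitrile oxide–alkene cycloaddition whose isoxazoline (C8=N–O–C11) is a temporary third ring.
- Retrosynthetic cuts, in order: C3–O acyl bond; C3–O and C4–O (osmylation of C3=C4); C6=C7 (dehydrogenation); the N–O and C=N bonds (unmasking); C4–CH3 (triflate coupling); then C7–C8 together with O–C11 (cycloaddition, ring B); C5–C6 (enolate prenylation); C10–C9 (conjugate addition of vinyl).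
- Forward: ring A is bought as 3-methylcyclohex-2-enone, the two side chains are placed on C10 and C5, and ring B is closed last together with the temporary isoxazoline, which is opened again four steps later.
- Stereochemistry: C10 from the chiral copper catalyst; C5 by equilibration next to the C4 ketone in the isoxazoline-locked decalone (trans fusion); C3 and C4 by osmylation on the α face opposite the axial C10 methyl; the Z ester geometry from angelic acid.

Key step: step 5

Remark: compounds 7–12 are carried as both epimers at C5, which converge in step 6; C7 of 12–19 is a temporary centre, drawn as the expected 7α-H epimer.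

**Route**

Step 1
Reactants: 1 3-methylcyclohex-2-en-1-one; 2 vinylmagnesium bromide
Product: 4 (R)-trimethyl[(3-methyl-3-vinylcyclohex-1-en-1-yl)oxy]silane, via aluminium enolate 3 (not isolated)
Conditions: 2, Me2AlCl, Et2O, 0 °C; then 1, Cu(O2CC4H3S) (10 mol%), chiral aminophosphine ligand (SimplePhos type, 11 mol%), −30 °C; then Me3SiOSO2CF3, −30 °C to rt
Reagents that add atoms: vinylmagnesium bromide 2, C=C[Mg]Br (vinyl group, transferred as dimethyl(vinyl)aluminium, C=C[Al](C)C); trimethylsilyl triflate, C[Si](C)(C)OS(=O)(=O)C(F)(F)F
Why: Copper-catalysed asymmetric conjugate addition of an alkenylalane to a β-substituted cyclohexenone builds the quaternary C10, the ligand enantiomer being chosen so that vinyl adds to the enone face that gives (R)-4, and O-silylation of the aluminium enolate stores the C4/C5 enolate regiochemistry for step 2.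

Step 2
Reactants: 4 (R)-trimethyl[(3-methyl-3-vinylcyclohex-1-en-1-yl)oxy]silane; 5 1-bromo-3-methylbut-2-ene
Product: 7 (3R)-3-methyl-2-(3-methylbut-2-en-1-yl)-3-vinylcyclohexan-1-one (both C2 epimers), via lithium enolate 6 (not isolated)
Conditions: MeLi, THF, 0 °C; then 5, HMPA, −78 to 0 °C
Reagents that add atoms: 1-bromo-3-methylbut-2-ene 5, CC(C)=CCBr
Why: Methyllithium cleaves the silyl enol ether to the regiodefined lithium enolate, which is C-alkylated by SN2 attack on the allylic bromide (enolate alkylation); the new C5 centre forms without useful bias between methyl and vinyl on the neighbouring quaternary carbon, which is harmless because C5 is equilibrated in step 6.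

Step 3
Reactants: 7 (3R)-3-methyl-2-(3-methylbut-2-en-1-yl)-3-vinylcyclohexan-1-one (both C2 epimers)
Product: 8 2-[(1R)-1-methyl-2-(3-methylbut-2-en-1-yl)-3-oxocyclohexyl]acetaldehyde (both C2 epimers)
Conditions: PdCl2(PhCN)2 (10 mol%), CuCl2·2H2O (10 mol%), AgNO2 (5 mol%), O2 (1 atm), t-BuOH/MeNO2 15:1, rt
Reagents that add atoms: dioxygen, O=O
Why: The nitrite-modified, aldehyde-selective Wacker oxidation places oxygen on the terminal carbon of a vinyl group attached to a quaternary centre (anti-Markovnikov), while the trisubstituted prenyl alkene and the ketone should not react, and no stereocentre is formed.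

Step 4
Reactants: 8 2-[(1R)-1-methyl-2-(3-methylbut-2-en-1-yl)-3-oxocyclohexyl]acetaldehyde (both C2 epimers)
Product: 9 2-[(1R)-1-methyl-2-(3-methylbut-2-en-1-yl)-3-oxocyclohexyl]acetaldehyde oxime (both C2 epimers)
Conditions: NH2OH·HCl (1.05 equiv), NaOAc, EtOH/H2O, 0 °C
Reagents that add atoms: hydroxylamine hydrochloride, NO.Cl
Why: Oxime condensation is much faster at the unhindered aldehyde than at the ring ketone flanked by the substituted C5, so one equivalent of hydroxylamine in the cold should give the aldoxime, either geometry of which serves in step 5.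

Step 5
Reactants: 9 2-[(1R)-1-methyl-2-(3-methylbut-2-en-1-yl)-3-oxocyclohexyl]acetaldehyde oxime (both C2 epimers)
Product: 12 tricyclic isoxazoline ketone (15-noreudesman-4-one bridged C8=N–O–C11; 7α-H; both C5 epimers), via hydroximoyl chloride 10 (not isolated), via nitrile oxide 11 (not isolated)
Conditions: aq. NaOCl (1.5 equiv), CH2Cl2, 0 °C to rt, 0.01 M, slow addition
Reagents that add atoms: none
Why: Hypochlorite chlorinates the aldoxime and base removes HCl, so nitrile oxide 11 forms slowly at high dilution and adds as a 1,3-dipole across the trisubstituted C7=C11 bond in a concerted, asynchronous [3+2] cycloaddition (intramolecular nitrile oxide–alkene cycloaddition, the isoxazoline route to β-hydroxy ketones being the closest known reaction type). Ring B closes by the C8–C7 bond in the 6-exo sense (C8 attacks the proximal alkene carbon and C11 stays outside ring B), and the temporary isoxazoline closes in the same event by the O–C11 bond, giving the fused and not the bridged adduct. Regioselectivity is secured by the four-atom tether C9–C10–C5–C6, which makes the fused mode the only unstrained one, and by the gem-dimethyl terminus, which takes the oxygen; the quaternary C10 favours the folded conformer (Thorpe–Ingold effect), slow generation of the dipole suppresses its dimerisation to a furoxan, and the ring ketone is not a dipolarophile. The only new stereocentre, C7, is temporary: a chair-like transition state of the forming ring B with the CMe2 terminus pseudo-equatorial should give 7α-H from either C5 epimer, and C7 becomes sp2 in step 10. No other centre is touched, so C10 is retained and the C5 epimers go on to the equilibration of step 6. In one event the step delivers ring B, the C7–C8 bond, the masked C8 carbonyl and the C11–O bond of the tertiary alcohol.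

Step 6
Reactants: 12 tricyclic isoxazoline ketone (both C5 epimers)
Product: 13 trans-fused tricyclic isoxazoline ketone (5α-H; 7α-H; 10β-CH3)
Conditions: NaOMe (0.2 equiv), MeOH, rt
Reagents that add atoms: none
Why: Base-mediated epimerisation through the C4 enolate equilibrates only C5, the sole enolisable stereocentre next to the ketone, and because the isoxazoline holds ring B in the chair with C11 equatorial the cis-fused epimer is confined to its strained conformer with axial C4 and C9 bonds, so the trans-fused 5α-H decalone should predominate as in 5α-4-oxo steroids (thermodynamic control, any cis-fused remainder being separated and resubmitted).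

Step 7
Reactants: 13 trans-fused tricyclic isoxazoline ketone
Product: 15 C3=C4 enol triflate of 13, via potassium enolate 14 (not isolated)
Conditions: KN(SiMe3)2, THF, −78 °C; then PhN(SO2CF3)2, −78 to 0 °C
Reagents that add atoms: N-phenylbis(trifluoromethanesulfonimide), O=S(=O)(N(c1ccccc1)S(=O)(=O)C(F)(F)F)C(F)(F)F
Why: Kinetic deprotonation by the bulky amide takes the less hindered C3 methylene and not the ring-fusion C5–H, and O-triflation of that enolate fixes the C3=C4 double bond without touching C5 (enol triflate formation).

Step 8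
Reactants: 15 C3=C4 enol triflate; 16 methylzinc chloride
Product: 17 eudesm-3-ene isoxazoline (C8=N–O–C11; 5α-H; 7α-H)
Conditions: Pd(PPh3)4 (5 mol%), THF, 50 °C
Reagents that add atoms: methylzinc chloride 16, C[Zn]Cl
Why: Negishi cross-coupling of the alkenyl triflate with the methylzinc reagent under zerovalent palladium catalysis installs the C4 methyl group with the double bond held at C3=C4, and the isoxazoline is inert to the organozinc.

Step 9
Reactants: 17 eudesm-3-ene isoxazoline
Product: 19 11-hydroxyeudesm-3-en-8-one (5α-H; 7α-H), via hydroxy imine 18 (not isolated)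
Conditions: Mo(CO)6 (1 equiv), MeCN/H2O 15:1, 80 °C
Reagents that add atoms: water, O
Why: Mo(CO)6 cleaves the weak N–O bond reductively and the resulting β-hydroxy imine is hydrolysed in the wet solvent, which unmasks the C8 ketone and the C11 tertiary alcohol (isoxazoline-to-aldol unmasking) and, unlike hydrogenolysis, leaves the C3=C4 alkene untouched.

Step 10
Reactants: 19 11-hydroxyeudesm-3-en-8-one
Product: 20 11-hydroxyeudesma-3,6-dien-8-one (5α-H)
Conditions: 2-iodoxybenzoic acid (IBX, 2.5 equiv), 4-methoxypyridine N-oxide, DMSO, rt to 40 °C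
Reagents that add atoms: none
Why: IBX-mediated α,β-dehydrogenation runs through the enol of the C8 ketone, and since C10 is quaternary only the C7 enol can lose a β-hydrogen, so the double bond can form only between C6 and C7; the tertiary alcohol is not oxidised and the mild N-oxide-accelerated conditions should spare the tertiary aldol from dehydration.

Step 11
Reactants: 20 11-hydroxyeudesma-3,6-dien-8-one
Product: 21 3α,4α,11-trihydroxyeudesm-6-en-8-one
Conditions: OsO4 (5 mol%), N-methylmorpholine N-oxide, acetone/H2O 8:1, rt
Reagents that add atoms: osmium tetroxide (catalytic oxygen carrier), O=[Os](=O)(=O)=O; N-methylmorpholine N-oxide, C[N+]1([O-])CCOCC1; water, O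
Why: Upjohn dihydroxylation takes the electron-rich trisubstituted C3=C4 alkene in preference to the electron-poor, hindered enone, and the suprafacial addition of OsO4 occurs on the α face opposite the axial C10 methyl group, which sets 3α-OH and 4α-OH (4β-CH3) together.

Step 12
Reactants: 21 3α,4α,11-trihydroxyeudesm-6-en-8-one; 22 angelic acid
Product: 23 3α-angeloyloxy-4α,11-dihydroxyeudesm-6-en-8-one (target)
Conditions: 22 (3 equiv), 2,4,6-trichlorobenzoyl chloride, Et3N, toluene, rt; then 21, 80 °C
Reagents that add atoms: angelic acid 22, C/C=C(/C)C(=O)O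
Why: Yamaguchi-type esterification through the preformed mixed anhydride acylates only the secondary C3 hydroxyl (the other two hydroxyls are tertiary), attack occurs at the unhindered angeloyl carbonyl, and the absence of a nucleophilic acyl-transfer catalyst should keep the Z double bond from isomerising to the tiglate.

**Compound list**

1 | 3-methylcyclohex-2-en-1-one | CC1=CC(=O)CCC1 | starting material
2 | vinylmagnesium bromide | C=C[Mg]Br | starting material
3 | dimethylaluminium (R)-3-methyl-3-vinylcyclohex-1-en-1-olate | C[Al](C)OC1=C[C@@](C)(C=C)CCC1 | intermediate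
4 | (R)-trimethyl[(3-methyl-3-vinylcyclohex-1-en-1-yl)oxy]silane | C[Si](C)(C)OC1=C[C@@](C)(C=C)CCC1 | intermediate
5 | 1-bromo-3-methylbut-2-ene (prenyl bromide) | CC(C)=CCBr | starting material
6 | lithium (R)-3-methyl-3-vinylcyclohex-1-en-1-olate | [Li]OC1=C[C@@](C)(C=C)CCC1 | intermediate
7 | (3R)-3-methyl-2-(3-methylbut-2-en-1-yl)-3-vinylcyclohexan-1-one, both C2 epimers | O=C1CCC[C@](C)(C=C)C1CC=C(C)C | intermediate
8 | 2-[(1R)-1-methyl-2-(3-methylbut-2-en-1-yl)-3-oxocyclohexyl]acetaldehyde, both C2 epimers | O=C1CCC[C@](C)(CC=O)C1CC=C(C)C | intermediate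
9 | 2-[(1R)-1-methyl-2-(3-methylbut-2-en-1-yl)-3-oxocyclohexyl]acetaldehyde oxime, both C2 epimers, E oxime drawn | O=C1CCC[C@](C)(C/C=N/O)C1CC=C(C)C | intermediate
10 | N-hydroxy-2-[(1R)-1-methyl-2-(3-methylbut-2-en-1-yl)-3-oxocyclohexyl]acetimidoyl chloride, both C2 epimers | O=C1CCC[C@](C)(CC(Cl)=NO)C1CC=C(C)C | intermediate
11 | 2-[(1R)-1-methyl-2-(3-methylbut-2-en-1-yl)-3-oxocyclohexyl]acetonitrile oxide, both C2 epimers | O=C1CCC[C@](C)(CC#[N+][O-])C1CC=C(C)C | intermediate
12 | tricyclic isoxazoline ketone: 15-noreudesman-4-one with C8 and C11 joined as C8=N–O–C11, 7α-H, 10β-CH3, both C5 epimers | O=C1CCC[C@]2(C)CC3=NOC(C)(C)[C@H]3CC12 | intermediate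
13 | trans-fused tricyclic isoxazoline ketone, 5α-H, 7α-H, 10β-CH3 | O=C1CCC[C@]2(C)CC3=NOC(C)(C)[C@H]3C[C@@H]12 | intermediate
14 | potassium C3=C4 enolate of 13 | [K]OC1=CCC[C@]2(C)CC3=NOC(C)(C)[C@H]3C[C@@H]12 | intermediate
15 | C3=C4 enol triflate of 13 (triflate on C4) | O=S(=O)(OC1=CCC[C@]2(C)CC3=NOC(C)(C)[C@H]3C[C@@H]12)C(F)(F)F | intermediate
16 | methylzinc chloride | C[Zn]Cl | starting material
17 | eudesm-3-ene isoxazoline (C8=N–O–C11), 5α-H, 7α-H | CC1=CCC[C@]2(C)CC3=NOC(C)(C)[C@H]3C[C@@H]12 | intermediate
18 | 8-iminoeudesm-3-en-11-ol, 5α-H, 7α-H | CC1=CCC[C@]2(C)CC(=N)[C@@H](C(C)(C)O)C[C@@H]12 | intermediate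
19 | 11-hydroxyeudesm-3-en-8-one, 5α-H, 7α-H | CC1=CCC[C@]2(C)CC(=O)[C@@H](C(C)(C)O)C[C@@H]12 | intermediate
20 | 11-hydroxyeudesma-3,6-dien-8-one, 5α-H | CC1=CCC[C@]2(C)CC(=O)C(C(C)(C)O)=C[C@@H]12 | intermediate
21 | 3α,4α,11-trihydroxyeudesm-6-en-8-one | O[C@@H]1CC[C@]2(C)CC(=O)C(C(C)(C)O)=C[C@H]2[C@]1(C)O | intermediate
22 | angelic acid, (Z)-2-methylbut-2-enoic acid | C/C=C(/C)C(=O)O | starting material
23 | 3α-angeloyloxy-4α,11-dihydroxyeudesm-6-en-8-one, (3R,4S,5R,10R) | C/C=C(/C)C(=O)O[C@@H]1CC[C@]2(C)CC(=O)C(C(C)(C)O)=C[C@H]2[C@]1(C)O | target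

Total step count: 12. Longest linear sequence: 12 steps (1 to 23).

**Steps most likely to fail**

Step 10. Enolisation toward the hindered C7 methine may be slow, so that loss of water from the tertiary aldol or retro-aldol loss of acetone overtakes the dehydrogenation. The fallback sets out from 19 and comes back at 21, replacing steps 10 and 11 by an elimination–ene sequence. The tertiary alcohol of 19 is eliminated with Burgess reagent (toluene, 50 °C) to the conjugated eudesma-3,7(11)-dien-8-one F1. OsO4 with N-methylmorpholine N-oxide then attacks only the C3=C4 bond, on the α face, to give 3α,4α-dihydroxyeudesm-7(11)-en-8-one F2. Photo-oxygenation (O2, tetraphenylporphyrin, visible light, CH2Cl2) performs a Schenck ene reaction in which the C6 hydrogen, on the group geminal to the carbonyl, is abstracted; this moves the double bond to C6=C7 and gives 11-hydroperoxy-3α,4α-dihydroxyeudesm-6-en-8-one F3. PPh3 reduces the hydroperoxide to 21.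

Step 1. Transfer of the unsubstituted vinyl group may proceed with low enantioselectivity or conversion, and silylation of the aluminium enolate may be incomplete. The fallback sets out from 2 and comes back at 4, with the roles of the two groups on C10 reversed. Reagent 2 is added to commercial 3-ethoxycyclohex-2-en-1-one F4, and the adduct 3-ethoxy-1-vinylcyclohex-2-en-1-ol F5 is hydrolysed with dilute HCl, without isolation, to 3-vinylcyclohex-2-en-1-one F6. MeMgBr is then added in the 1,4 sense under copper catalysis with a chiral N-heterocyclic carbene ligand (Cu(OSO2CF3)2, chiral imidazolinium salt, Et2O, −30 °C), a ligand class known to direct Grignard reagents to the 4-position of such dienones. The bromomagnesium (R)-3-methyl-3-vinylcyclohex-1-en-1-olate F7 so formed is silylated with Me3SiCl, Et3N and HMPA to give 4.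

Step 12. Acylation of the hindered axial C3 hydroxyl may be slow, and the activated angeloyl group may isomerise from Z to E during the heating. The fallback sets out from 21 and comes back at 23, building the double bond on the ester instead of transferring it. The C3 hydroxyl is esterified with 2-[bis(2,2,2-trifluoroethoxy)phosphoryl]propanoic acid F8 (DCC, DMAP, CH2Cl2) to give the C3 phosphonopropanoate F9. A Still–Gennari olefination of F9 with acetaldehyde (KN(SiMe3)2, 18-crown-6, THF, −78 °C) then forms the Z-trisubstituted alkene of the angelate, giving 23.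

**Further compounds**

F1 | step 10 | eudesma-3,7(11)-dien-8-one, 5α-H | CC1=CCC[C@]2(C)CC(=O)C(=C(C)C)C[C@@H]12
F2 | step 10 | 3α,4α-dihydroxyeudesm-7(11)-en-8-one | O[C@@H]1CC[C@]2(C)CC(=O)C(=C(C)C)C[C@H]2[C@]1(C)O
F3 | step 10 | 11-hydroperoxy-3α,4α-dihydroxyeudesm-6-en-8-one | O[C@@H]1CC[C@]2(C)CC(=O)C(C(C)(C)OO)=C[C@H]2[C@]1(C)O
F4 | step 1 | 3-ethoxycyclohex-2-en-1-one | CCOC1=CC(=O)CCC1
F5 | step 1 | 3-ethoxy-1-vinylcyclohex-2-en-1-ol | CCOC1=CC(O)(C=C)CCC1
F6 | step 1 | 3-vinylcyclohex-2-en-1-one | C=CC1=CC(=O)CCC1
F7 | step 1 | bromomagnesium (R)-3-methyl-3-vinylcyclohex-1-en-1-olate | Br[Mg]OC1=C[C@@](C)(C=C)CCC1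
F8 | step 12 | 2-[bis(2,2,2-trifluoroethoxy)phosphoryl]propanoic acid | CC(C(=O)O)P(=O)(OCC(F)(F)F)OCC(F)(F)F
F9 | step 12 | 3α-{2-[bis(2,2,2-trifluoroethoxy)phosphoryl]propanoyloxy}-4α,11-dihydroxyeudesm-6-en-8-one | CC(C(=O)O[C@@H]1CC[C@]2(C)CC(=O)C(C(C)(C)O)=C[C@H]2[C@]1(C)O)P(=O)(OCC(F)(F)F)OCC(F)(F)F
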